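**Retrosynthetic overview**
- Target 20 ⇐ methyl ester 19 (fluoride desilylation) ⇐ acid 18 (O-methylation of the carboxylate).
- Key disconnection: the C6–O diaryl ether bond and the C1–carboxyl bond of ring A are cut together, so 18 ⇒ aryne 16 (from silyl triflate 10) + the potassium phenoxide of ring B phenol 13 + CO2 14.
- Feature used: on ring A the ester carbon C1 sits between C2 (prenyloxy) and C6 (aryloxy). C1 and C6 can therefore be the two carbons of an aryne, and the C2 oxygen sends the nucleophile to C6 and the electrophile to C1.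
- 10 ⇐ orcinol 1 + prenyl bromide 2 (mono-ether, carbamate-directed lithiation/silylation between the two oxygens, carbamate-to-triflate exchange); 13 ⇐ aldehyde 11 (reduction, silylation of the primary hydroxyl).
- No ring is formed in the route (both benzene rings are purchased) and the target has no stereocentre.

Key step: step 7

Assumption: 2-hydroxy-3,5-dimethoxybenzaldehyde 11 and anhydrous orcinol 1 are taken as purchased materials; the target is achiral, so no configuration has to be set or protected.

**Route**

Step 1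
Reactants: 1 orcinol (5-methylbenzene-1,3-diol); 2 prenyl bromide (1-bromo-3-methylbut-2-ene)
Product: 3 3-methyl-5-[(3-methylbut-2-en-1-yl)oxy]phenol
Conditions: 1 (3 equiv), 2 (1 equiv), K2CO3, DMF, rt; aqueous wash removes excess 1
Reagents that add atoms: none
Why: Williamson O-alkylation of a phenoxide by the allylic bromide, in which a threefold excess of the symmetrical diol holds the reaction at the mono-ether and the polar aprotic medium favours O- over C-prenylation.

Step 2
Reactants: 3 3-methyl-5-[(3-methylbut-2-en-1-yl)oxy]phenol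
Product: 4 3-methyl-5-[(3-methylbut-2-en-1-yl)oxy]phenyl N-(propan-2-yl)carbamate
Conditions: i-PrNCO, Et3N (cat.), CH2Cl2, rt
Reagents that add atoms: isopropyl isocyanate, CC(C)N=C=O
Why: Amine-catalysed addition of the phenol to the isocyanate gives the N–H carbamate, a strong directing group for ortho-metalation that can later be removed under mild base.

Step 3
Reactants: 4 3-methyl-5-[(3-methylbut-2-en-1-yl)oxy]phenyl N-(propan-2-yl)carbamate
Product: 8 5-methyl-3-[(3-methylbut-2-en-1-yl)oxy]-2-(trimethylsilyl)phenyl N-(propan-2-yl)carbamate, via N-silyl carbamate 5 (not isolated), via aryllithium 6 (not isolated), via bis-silyl carbamate 7 (not isolated)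
Conditions: TBSOTf, TMEDA, Et2O, 0 °C to rt; then n-BuLi, TMEDA, −78 °C; then TMSCl, −78 °C to rt; aq NaHSO4 work-up
Reagents that add atoms: chlorotrimethylsilane, C[Si](C)(C)Cl; tert-butyldimethylsilyl triflate, CC(C)(C)[Si](C)(C)OS(=O)(=O)C(F)(F)F (silyl group held by 5, 6 and 7 only); n-butyllithium, [Li]CCCC (lithium held by 6 only)
Why: Directed ortho-metalation: once the carbamate N–H is masked in the flask as its N-silyl derivative, n-BuLi/TMEDA at −78 °C removes the ring proton flanked by both oxygen directing groups (the kinetically preferred site, well ahead of the allylic O–CH2 of the prenyl ether), TMSCl silylates the aryllithium and the labile N–Si bond is hydrolysed on acidic work-up.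

Step 4
Reactants: 8 5-methyl-3-[(3-methylbut-2-en-1-yl)oxy]-2-(trimethylsilyl)phenyl N-(propan-2-yl)carbamate
Product: 10 5-methyl-3-[(3-methylbut-2-en-1-yl)oxy]-2-(trimethylsilyl)phenyl trifluoromethanesulfonate, via ortho-silylphenol 9 (not isolated)
Conditions: DBU, Et2NH, MeCN, 40 °C; then PhNTf2, rt
Reagents that add atoms: N-phenylbis(trifluoromethanesulfonimide), O=S(=O)(N(c1ccccc1)S(=O)(=O)C(F)(F)F)C(F)(F)F
Why: DBU deprotonates the carbamate N–H and the phenoxide is expelled together with isopropyl isocyanate (E1cB), which Et2NH scavenges as a urea, and the phenoxide is triflated in the same flask, so the protodesilylation-prone ortho-silylphenol is never handled.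

Step 5
Reactants: 11 2-hydroxy-3,5-dimethoxybenzaldehyde
Product: 12 2-(hydroxymethyl)-4,6-dimethoxyphenol
Conditions: NaBH4, MeOH, 0 °C; aq NH4Cl quench
Reagents that add atoms: none
Why: Borohydride reduction of an aromatic aldehyde to the benzylic alcohol, with a near-neutral quench so that the electron-rich salicyl alcohol does not lose water.

Step 6
Reactants: 12 2-(hydroxymethyl)-4,6-dimethoxyphenol
Product: 13 2-({[tert-butyl(dimethyl)silyl]oxy}methyl)-4,6-dimethoxyphenol
Conditions: TBSCl (1.05 equiv), imidazole, CH2Cl2, 0 °C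
Reagents that add atoms: tert-butyldimethylsilyl chloride, CC(C)(C)[Si](C)(C)Cl
Why: Chemoselective silylation, since the unhindered primary benzylic hydroxyl reacts with TBSCl/imidazole much faster than the phenol, which is flanked by two ortho substituents and hydrogen-bonded.

Step 7
Reactants: 10 5-methyl-3-[(3-methylbut-2-en-1-yl)oxy]-2-(trimethylsilyl)phenyl trifluoromethanesulfonate; 13 2-({[tert-butyl(dimethyl)silyl]oxy}methyl)-4,6-dimethoxyphenol; 14 carbon dioxide
Product: 18 2-[2-({[tert-butyl(dimethyl)silyl]oxy}methyl)-4,6-dimethoxyphenoxy]-4-methyl-6-[(3-methylbut-2-en-1-yl)oxy]benzoic acid, via potassium phenoxide 15 (not isolated), via aryne 16 (not isolated), via arylpotassium 17 (not isolated)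
Conditions: 13 (1.5 equiv), KH (1.5 equiv), THF, 0 °C to rt; then dried KF, 18-crown-6, CO2 (1 atm), THF, 0 °C, slow addition of 10 (1 equiv), then rt; cold aq KHSO4 work-up
Reagents that add atoms: potassium hydride, [KH] (potassium held by 15 and 17 only)
Why: Proposed new method: fluoride attacks the trimethylsilyl group of 10 and the ortho triflate leaves to give aryne 16, whose triple bond spans the future C1 and C6 of ring A; phenoxide 15 adds at C6, the aryne carbon remote from the C2 prenyloxy group, so the negative charge develops at C1 beside the electron-withdrawing C2–O bond, and this aryl anion 17, now flanked by two oxygens, adds to CO2 to give the carboxylate that is protonated to 18 on work-up. The closest known reaction types are the three-component coupling of arynes with amines and CO2 to anthranilic acids under KF/18-crown-6 in THF, the fluoride-mediated O-arylation of phenols by ortho-silylaryl triflates, and the regioselective addition of nucleophiles to 3-alkoxybenzynes; what is new is an anionic oxygen nucleophile in the CO2-trapping manifold. No ring is closed and no stereocentre is formed. The step needs three selectivities: regiochemistry, set by the inductive and distortion effect of the C2 alkoxy group; O- rather than C-arylation, ensured because both ortho positions and the para position of 15 are substituted; and carboxylation rather than protonation of 17, favoured by a phenoxide preformed with KH (which leaves only H2), aprotic THF in place of an acidic nitrile solvent, dried KF/18-crown-6 and a CO2-saturated solution into which 10 is fed slowly. The phenoxide is used in excess so that it, and not the product carboxylate, captures the aryne.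

Step 8
Reactants: 18 2-[2-({[tert-butyl(dimethyl)silyl]oxy}methyl)-4,6-dimethoxyphenoxy]-4-methyl-6-[(3-methylbut-2-en-1-yl)oxy]benzoic acid
Product: 19 methyl 2-[2-({[tert-butyl(dimethyl)silyl]oxy}methyl)-4,6-dimethoxyphenoxy]-4-methyl-6-[(3-methylbut-2-en-1-yl)oxy]benzoate
Conditions: MeI, K2CO3, DMF, rt
Reagents that add atoms: iodomethane, CI
Why: SN2 O-alkylation of the carboxylate by MeI, the reliable way to esterify a 2,6-disubstituted benzoic acid that resists Fischer esterification, under conditions that leave the silyl ether and the prenyl ether untouched.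

Step 9
Reactants: 19 methyl 2-[2-({[tert-butyl(dimethyl)silyl]oxy}methyl)-4,6-dimethoxyphenoxy]-4-methyl-6-[(3-methylbut-2-en-1-yl)oxy]benzoate
Product: 20 methyl 2-[2-(hydroxymethyl)-4,6-dimethoxyphenoxy]-4-methyl-6-[(3-methylbut-2-en-1-yl)oxy]benzoate (target CNP0573678.0)
Conditions: TBAF, AcOH, THF, 0 °C to rt
Reagents that add atoms: none
Why: Fluoride-induced cleavage of the Si–O bond, with acetic acid buffering the alkoxide as it forms so that it cannot attack the neighbouring methyl ester, while the prenyl ether, diaryl ether and ester are inert.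

**Compound list**
1 | orcinol (5-methylbenzene-1,3-diol) | Cc1cc(O)cc(O)c1 | starting material
2 | prenyl bromide (1-bromo-3-methylbut-2-ene) | CC(C)=CCBr | starting material
3 | 3-methyl-5-[(3-methylbut-2-en-1-yl)oxy]phenol | CC(C)=CCOc1cc(C)cc(O)c1 | intermediate
4 | 3-methyl-5-[(3-methylbut-2-en-1-yl)oxy]phenyl N-(propan-2-yl)carbamate | CC(C)=CCOc1cc(C)cc(OC(=O)NC(C)C)c1 | intermediate
5 | 3-methyl-5-[(3-methylbut-2-en-1-yl)oxy]phenyl N-[tert-butyl(dimethyl)silyl]-N-(propan-2-yl)carbamate (not isolated) | CC(C)=CCOc1cc(C)cc(OC(=O)N(C(C)C)[Si](C)(C)C(C)(C)C)c1 | intermediate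
6 | 2-lithio derivative of 5, lithium on the ring carbon between the two oxygens (not isolated) | [Li]c1c(OCC=C(C)C)cc(C)cc1OC(=O)N(C(C)C)[Si](C)(C)C(C)(C)C | intermediate
7 | 5-methyl-3-[(3-methylbut-2-en-1-yl)oxy]-2-(trimethylsilyl)phenyl N-[tert-butyl(dimethyl)silyl]-N-(propan-2-yl)carbamate (not isolated) | C[Si](C)(C)c1c(OCC=C(C)C)cc(C)cc1OC(=O)N(C(C)C)[Si](C)(C)C(C)(C)C | intermediate
8 | 5-methyl-3-[(3-methylbut-2-en-1-yl)oxy]-2-(trimethylsilyl)phenyl N-(propan-2-yl)carbamate | C[Si](C)(C)c1c(OCC=C(C)C)cc(C)cc1OC(=O)NC(C)C | intermediate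
9 | 5-methyl-3-[(3-methylbut-2-en-1-yl)oxy]-2-(trimethylsilyl)phenol (not isolated) | C[Si](C)(C)c1c(OCC=C(C)C)cc(C)cc1O | intermediate
10 | 5-methyl-3-[(3-methylbut-2-en-1-yl)oxy]-2-(trimethylsilyl)phenyl trifluoromethanesulfonate | CC(C)=CCOc1cc(C)cc(OS(=O)(=O)C(F)(F)F)c1[Si](C)(C)C | intermediate
11 | 2-hydroxy-3,5-dimethoxybenzaldehyde | COc1cc(C=O)c(O)c(OC)c1 | starting material
12 | 2-(hydroxymethyl)-4,6-dimethoxyphenol | COc1cc(CO)c(O)c(OC)c1 | intermediate
13 | 2-({[tert-butyl(dimethyl)silyl]oxy}methyl)-4,6-dimethoxyphenol | COc1cc(OC)c(O)c(CO[Si](C)(C)C(C)(C)C)c1 | intermediate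
14 | carbon dioxide | O=C=O | starting material
15 | potassium 2-({[tert-butyl(dimethyl)silyl]oxy}methyl)-4,6-dimethoxyphenoxide (not isolated) | [K+].[O-]c1c(CO[Si](C)(C)C(C)(C)C)cc(OC)cc1OC | intermediate
16 | 5-methyl-3-[(3-methylbut-2-en-1-yl)oxy]benzyne (1,2-didehydrobenzene, not isolated) | CC(C)=CCOC1=CC(C)=CC#C1 | intermediate
17 | arylpotassium from addition of 15 to 16, potassium on ring A C1 between the prenyloxy and aryloxy carbons (not isolated) | [K]c1c(OCC=C(C)C)cc(C)cc1Oc1c(CO[Si](C)(C)C(C)(C)C)cc(OC)cc1OC | intermediate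
18 | 2-[2-({[tert-butyl(dimethyl)silyl]oxy}methyl)-4,6-dimethoxyphenoxy]-4-methyl-6-[(3-methylbut-2-en-1-yl)oxy]benzoic acid | OC(=O)c1c(OCC=C(C)C)cc(C)cc1Oc1c(CO[Si](C)(C)C(C)(C)C)cc(OC)cc1OC | intermediate
19 | methyl 2-[2-({[tert-butyl(dimethyl)silyl]oxy}methyl)-4,6-dimethoxyphenoxy]-4-methyl-6-[(3-methylbut-2-en-1-yl)oxy]benzoate | COC(=O)c1c(OCC=C(C)C)cc(C)cc1Oc1c(CO[Si](C)(C)C(C)(C)C)cc(OC)cc1OC | intermediate
20 | methyl 2-[2-(hydroxymethyl)-4,6-dimethoxyphenoxy]-4-methyl-6-[(3-methylbut-2-en-1-yl)oxy]benzoate | COC(=O)c1c(OCC=C(C)C)cc(C)cc1Oc1c(CO)cc(OC)cc1OC | target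

**Step count**
Total: 9 steps. Longest linear sequence: 7 steps (steps 1, 2, 3, 4, 7, 8, 9); the ring B arm (steps 5 and 6) joins at step 7.

**Steps most likely to fail**

Step 7 (proposed new method). What may go wrong: protonation of aryl anion 17 (by traces of water, the crown ether, THF or the benzylic CH2 of ring B) may outrun CO2 capture and leave only the hydro-diaryl ether. Under CO2 the phenoxide 15 may rest as its carbonate and add too slowly, so that the aryne is lost to oligomers. Fluoride may also strip the silyl ether during the run.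

Fallback, known chemistry, sets out from carbamate 4 and comes back at target 20. The carboxyl carbon is placed by the same directed lithiation and the diaryl ether is then made with copper.
- Carbamate 4 is N-silylated and lithiated as in step 3 (via 5 and 6), and 6 is quenched with methyl chloroformate instead of TMSCl. This gives the N-silylated ester methyl 2-({[tert-butyl(dimethyl)silyl](propan-2-yl)carbamoyl}oxy)-4-methyl-6-[(3-methylbut-2-en-1-yl)oxy]benzoate F1 in the flask and, after NaHSO4 work-up, methyl 4-methyl-6-[(3-methylbut-2-en-1-yl)oxy]-2-[(propan-2-ylcarbamoyl)oxy]benzoate F2.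
- DBU/Et2NH in MeCN at 40 °C releases the salicylate methyl 2-hydroxy-4-methyl-6-[(3-methylbut-2-en-1-yl)oxy]benzoate F3.
- Ullmann diaryl ether coupling of F3 with commercial 2-bromo-3,5-dimethoxybenzaldehyde (CuI, picolinic acid, K3PO4, DMSO, 90 °C; the ortho formyl group activates the bromide) gives methyl 2-(2-formyl-4,6-dimethoxyphenoxy)-4-methyl-6-[(3-methylbut-2-en-1-yl)oxy]benzoate F4.
- NaBH4 in MeOH/THF at 0 °C reduces the aldehyde and gives 20 directly, with no silyl group on ring B.

Step 3. What may go wrong: n-BuLi may deprotonate the allylic O–CH2 of the prenyl ether or attack it in SN2' fashion in competition with ring metalation. The lithiated carbamate may also undergo anionic Fries migration if it warms before silylation.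

Fallback, sets out from orcinol 1 and comes back at triflate 10. The ring carbanion is made by iodine–lithium exchange, which is faster than any deprotonation, and silicon is delivered from oxygen.
- Orcinol 1 is iodinated between its hydroxyls (I2, NaHCO3, THF/H2O, 0 °C) to 2-iodo-5-methylbenzene-1,3-diol F5.
- Mono-prenylation with 2 (K2CO3, DMF, rt, excess diol) gives 2-iodo-5-methyl-3-[(3-methylbut-2-en-1-yl)oxy]phenol F6.
- Hexamethyldisilazane (neat, 80 °C) gives the aryl silyl ether {2-iodo-5-methyl-3-[(3-methylbut-2-en-1-yl)oxy]phenoxy}trimethylsilane F7.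
- n-BuLi in THF at −78 °C triggers the exchange and the O-to-C silyl migration (retro-Brook) to lithium 5-methyl-3-[(3-methylbut-2-en-1-yl)oxy]-2-(trimethylsilyl)phenoxide F8, which is triflated in the flask with Tf2O to give 10.

Step 9. What may go wrong: the benzylic alkoxide freed under fluoride may attack the ring A methyl ester across the diaryl ether (transesterification to the eight-membered lactone with loss of methanol), or the basic medium may damage the ester.

Fallback, sets out from acid 18 and comes back at target 20. The silyl group is removed at the carboxylate stage, where the carbonyl is not electrophilic, and the ester is made last under neutral conditions.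
- Acid 18 with TBAF in THF at rt gives 2-[2-(hydroxymethyl)-4,6-dimethoxyphenoxy]-4-methyl-6-[(3-methylbut-2-en-1-yl)oxy]benzoic acid F9.
- Trimethylsilyldiazomethane in toluene/MeOH at 0 °C methylates only the carboxylic acid and gives 20.

Further compounds
F1 | step 7 | methyl 2-({[tert-butyl(dimethyl)silyl](propan-2-yl)carbamoyl}oxy)-4-methyl-6-[(3-methylbut-2-en-1-yl)oxy]benzoate | COC(=O)c1c(OCC=C(C)C)cc(C)cc1OC(=O)N(C(C)C)[Si](C)(C)C(C)(C)C
F2 | step 7 | methyl 4-methyl-6-[(3-methylbut-2-en-1-yl)oxy]-2-[(propan-2-ylcarbamoyl)oxy]benzoate | COC(=O)c1c(OCC=C(C)C)cc(C)cc1OC(=O)NC(C)C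
F3 | step 7 | methyl 2-hydroxy-4-methyl-6-[(3-methylbut-2-en-1-yl)oxy]benzoate | COC(=O)c1c(O)cc(C)cc1OCC=C(C)C
F4 | step 7 | methyl 2-(2-formyl-4,6-dimethoxyphenoxy)-4-methyl-6-[(3-methylbut-2-en-1-yl)oxy]benzoate | COC(=O)c1c(OCC=C(C)C)cc(C)cc1Oc1c(C=O)cc(OC)cc1OC
F5 | step 3 | 2-iodo-5-methylbenzene-1,3-diol | Cc1cc(O)c(I)c(O)c1
F6 | step 3 | 2-iodo-5-methyl-3-[(3-methylbut-2-en-1-yl)oxy]phenol | CC(C)=CCOc1cc(C)cc(O)c1I
F7 | step 3 | {2-iodo-5-methyl-3-[(3-methylbut-2-en-1-yl)oxy]phenoxy}trimethylsilane | CC(C)=CCOc1cc(C)cc(O[Si](C)(C)C)c1I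
F8 | step 3 | lithium 5-methyl-3-[(3-methylbut-2-en-1-yl)oxy]-2-(trimethylsilyl)phenoxide | [Li+].[O-]c1cc(C)cc(OCC=C(C)C)c1[Si](C)(C)C
F9 | step 9 | 2-[2-(hydroxymethyl)-4,6-dimethoxyphenoxy]-4-methyl-6-[(3-methylbut-2-en-1-yl)oxy]benzoic acid | OC(=O)c1c(OCC=C(C)C)cc(C)cc1Oc1c(CO)cc(OC)cc1OC
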